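## The problem

The target 18 is an isoflavone: a chromen-4-one (rings A and C) that carries the 3,4-dimethoxyphenyl ring B at C3. Ring A is substituted at every carbon except C5, with OMe at C6, a free OH at C7 and a 3-methylbut-2-enyl (prenyl) group at C8. A synthesis therefore has to join ring B to C3 and close ring C, keep the C7 oxygen distinct from three methyl ethers, and place the prenyl group on C8 only. There is no stereocentre and no stereogenic double bond in 18, so nothing has to be controlled there; only the geometry of one acyclic alkene on the way matters, and it corrects itself. The prenyl group is the fragile part: protic and Lewis acids protonate its trisubstituted alkene and close it onto O7 as a 2,2-dimethylchroman, so it cannot be present when strong acid is used, and ring C in turn opens at C2 in hot aqueous base. The feature that makes the key step possible lies in ring A: C4a is para to the C7 oxygen and ortho to the O1 ether oxygen and has only one substituted neighbour, whereas C8, the other carbon ortho to O1, lies between two oxygens. An acyl carbon tethered through O1–C2=C3 can therefore be delivered to C4a by electrophilic substitution, forming C4–C4a and closing ring C in one operation. The oxygen pattern that results (O1, O7, OMe at C6) is that of isovanillin once its formyl group is exchanged for OH, and because C6 is blocked by OMe a sigmatropic shift from O7 can end only at C8.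

## Retrosynthesis

**C8–prenyl bond.** The bond between C8 and the prenyl CH2 of 18 is cut first, and the five-carbon unit is returned to O7 as the 1,1-dimethylallyl ether 16. The forward reaction is an aromatic Claisen rearrangement through the transient dienone 17. Direct C-prenylation of phenol 12 would give O- and C-alkylation mixtures, and a cross-coupling would need a halogen at C8. The sigmatropic shift turns the tertiary ether into the linear prenyl group and has only C8 to go to. Ether 16 comes from the propargyl ether 15 by semihydrogenation, and 15 from phenol 12 and the alkynol 13, activated in the flask as its trifluoroacetate 14. This removes the acid-sensitive side chain from all earlier chemistry and leaves a flat, robust 7-hydroxyisoflavone.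

**O7 protecting group.** Phenol 12 is traced to its isopropyl ether 11. The C7 oxygen must be told apart from three methyl ethers through a strongly acidic ring closure. A methoxymethyl or silyl group would not survive that closure, and a benzyl ether would be at risk in it. An isopropyl ether survives acid and base and is removed by a boron trihalide without loss of the methyl ethers, none of which sits peri to the C4 carbonyl. The forward step must be chemoselective for the secondary alkyl ether.

**C4–C4a bond (key disconnection).** Cutting C4–C4a of 11 opens ring C to the acrylic acid 10, in which ring A hangs on the enol ether oxygen and ring B on the α-carbon. Three neighbouring cuts were weighed: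
- Closing O1–C2 from a deoxybenzoin first needs an ortho-hydroxyaryl ketone, made by an intermolecular acylation.
- Closing O1–C8a needs a halogen at C8a.
- Attaching ring B to a 3-halochromone by cross-coupling still needs the chromone.

The C4–C4a cut makes the difficult aryl–carbonyl bond intramolecularly at the most nucleophilic free carbon of ring A. Acid 10 is acyclic and is assembled from two simple arenes. The forward step must acylate C4a and not C8, and the aryloxy group must be cis to the carboxyl carbon at the moment of closure.

**O1–C2 bond.** Acid 10 is the saponification product of methyl ester 9. The enol ether C–O bond of 9 is cut to give phenol 4 and the enol tosylate 8. The forward reaction is an addition–elimination at the β-carbon of an acrylate. It needs no metal and joins the two halves convergently, which is preferred to building the enol ether on a preformed aryl ether. The forward step must put oxygen, not sulfur, of the tosylate under attack and should keep the Z geometry.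

**C2–C3 bond.** Tosylate 8 comes from the enol 7, and 7 from methyl (3,4-dimethoxyphenyl)acetate 5 and methyl formate 6 by cutting the bond between the α-carbon and the formyl carbon. This crossed Claisen condensation brings in C2 of the chromone as a one-carbon unit, and both partners are commercial. The tosylation must be O-selective and should favour the Z enol derivative.

**Ring A phenol.** Phenol 4 is derived from aldehyde 2 by exchanging the formyl group for OH through the formate 3, and 2 from isovanillin 1 by O-isopropylation. The free OH of 1 becomes O7, its OMe becomes the C6 methoxy group and its formyl-bearing carbon becomes C8a. No ring A carbon–oxygen bond has to be made on an unfunctionalised arene.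

## Roads not taken

**Alternative 1:** Ring A would be built by cycloaddition, cutting C5–C6 and C7–C8. The 2-pyrone A2, which carries the prenyl group, an acetoxy group and an ester, would react with the bis-silyl ketene acetal A3. Loss of CO2 and Me3SiOH from the adduct would give the benzoate A1.
- Merits: every substituent of ring A is fixed by the regiochemistry of one cycloaddition, and the prenyl group arrives at its final carbon without any late rearrangement or protecting-group exchange at O7. In this respect the road is better than the chosen plan, which spends four steps after ring closure on the side chain.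
- Weak points: A2 is a densely substituted heterocycle that needs its own multistep synthesis. A1 still lacks ring C and ring B, so the ester must be turned into an aryl benzyl ketone and then into the pyranone. All of this must be done with a free phenol, a migration-prone aryl acetate and the acid-sensitive prenyl group on board.
- Comparison: the chosen plan takes ring A ready-made from isovanillin, closes ring C with ring B already attached, and keeps the prenyl group out of all harsh steps.

**Alternative 2:** Ring A would be made from a squaric ester by cutting C4a–C8a. Heating the 4-vinylcyclobutenone A5 would open it to a dienylketene, whose six-electron electrocyclisation and tautomerisation would give phenol A4.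
- Merits: the thermal step is neutral and regiochemically unambiguous. A4 already bears the prenyl group ortho to the phenol oxygen and the isopropyl-protected O7. It could in principle replace phenol 4 in the chosen route and remove three of the four closing steps, which would be a real gain in step economy.
- Weak points: the prenyl group would then have to pass through the strongly acidic closure of ring C and a boron trihalide deprotection on the neighbouring oxygen. Both conditions favour protonation of the alkene and chroman formation. A5 also needs several low-temperature organometallic additions to the squarate with regiocontrol and an O-methylation of a tertiary alcohol, against two routine steps for 4.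
- Comparison: the chosen plan accepts a longer end game in exchange for intermediates that tolerate the key step.

**Alternative 3:** Ring C would be closed at O1–C8a. The enolate oxygen of the 2-bromoaryl formyl ketone A7 would displace bromide under CuI (monovalent copper) and K2CO3 to give the protected isoflavone A6.
- Merits: the closure is basic and mild, so the prenyl group can be present, and only one deprotection follows. The closure does not depend on the nucleophilicity of ring A. In functional-group tolerance and in the number of steps after the key step this road is better.
- Weak points: A7 contains a pentasubstituted arene with bromine between the acyl group and the prenyl group. Making that arene regioselectively is the real problem of the target, moved to an earlier stage. The C–O coupling must also take place at a bromide with two ortho substituents, in competition with deformylation of the 1,3-dicarbonyl unit. The acid needed for the methoxymethyl group acts on a phenol next to a prenyl group.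
- Comparison: the chosen plan has precursors that are each two or three routine steps from commercial materials, and a ring closure whose regiochemistry is set by the substitution pattern itself.

Key step: step 7

Assumption: compounds 7–10 are drawn as Z isomers (oxygen substituent on the side of the carboxyl carbon), the geometry expected from a lithium-chelated enolate and a retentive addition–elimination. Any E isomer in 9 or 10 is carried through, because the push–pull alkene equilibrates in the acid of step 7.

## Route

Step 1
Reactants: 1 isovanillin (3-hydroxy-4-methoxybenzaldehyde)
Product: 2 3-isopropoxy-4-methoxybenzaldehyde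
Conditions: 2-bromopropane, K2CO3, DMF, 70 °C
Reagents that add atoms: 2-bromopropane, CC(C)Br
Why: Williamson ether synthesis; the phenoxide of 1 is alkylated by the secondary bromide in a dipolar aprotic solvent and the aldehyde is inert.

Step 2
Reactants: 2 3-isopropoxy-4-methoxybenzaldehyde
Product: 4 3-isopropoxy-4-methoxyphenol, via aryl formate 3 (not isolated)
Conditions: mCPBA, CH2Cl2, rt; then KOH, MeOH/H2O, 0 °C; HCl work-up
Reagents that add atoms: 3-chloroperbenzoic acid (mCPBA), OOC(=O)c1cccc(Cl)c1
Why: Dakin-type Baeyer–Villiger oxidation; the electron-rich aryl group (para methoxy) migrates to oxygen in preference to hydride, and the resulting formate is cleaved by hydroxide to the phenol.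

Step 3
Reactants: 5 methyl (3,4-dimethoxyphenyl)acetate; 6 methyl formate
Product: 7 methyl (Z)-2-(3,4-dimethoxyphenyl)-3-hydroxyacrylate (enol form of the α-formyl ester)
Conditions: NaH, THF, 0 °C to rt; aq. HCl work-up
Reagents that add atoms: none
Why: Crossed Claisen condensation (C-formylation); the benzylic ester enolate attacks the non-enolisable formate and the product is held as its sodium enolate, which drives the equilibrium, and acidification should give the hydrogen-bonded Z enol.

Step 4
Reactants: 7 methyl (Z)-2-(3,4-dimethoxyphenyl)-3-hydroxyacrylate
Product: 8 methyl (Z)-2-(3,4-dimethoxyphenyl)-3-(4-methylphenylsulfonyloxy)acrylate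
Conditions: TsCl, TMEDA, LiCl, MeCN, 0 °C
Reagents that add atoms: p-toluenesulfonyl chloride, Cc1ccc(S(=O)(=O)Cl)cc1
Why: Enol O-sulfonylation of a 1,3-dicarbonyl compound; lithium chelation holds the enolate oxygen cis to the ester carbonyl, so the Z enol tosylate should predominate.

Step 5
Reactants: 8 methyl (Z)-2-(3,4-dimethoxyphenyl)-3-(4-methylphenylsulfonyloxy)acrylate; 4 3-isopropoxy-4-methoxyphenol
Product: 9 methyl (Z)-2-(3,4-dimethoxyphenyl)-3-(3-isopropoxy-4-methoxyphenoxy)acrylate
Conditions: K2CO3, DMF, 0 °C to rt, argon
Reagents that add atoms: none
Why: Nucleophilic vinylic substitution by addition–elimination; the phenoxide adds to the β-carbon of the acrylate and tosylate leaves from the ester-stabilised carbanion, expected largely with retention, which places the aryloxy group cis to the ester.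

Step 6
Reactants: 9 methyl (Z)-2-(3,4-dimethoxyphenyl)-3-(3-isopropoxy-4-methoxyphenoxy)acrylate
Product: 10 (Z)-2-(3,4-dimethoxyphenyl)-3-(3-isopropoxy-4-methoxyphenoxy)acrylic acid
Conditions: LiOH, THF/MeOH/H2O, rt; then dilute HCl to pH 3–4, 0 °C
Reagents that add atoms: lithium hydroxide, [Li+].[OH-]
Why: Ester saponification; the carboxylate, once formed, deactivates the push–pull alkene towards further attack, and cold, mild acidification spares the enol ether.

Step 7
Reactants: 10 (Z)-2-(3,4-dimethoxyphenyl)-3-(3-isopropoxy-4-methoxyphenoxy)acrylic acid
Product: 11 3-(3,4-dimethoxyphenyl)-7-isopropoxy-6-methoxychromen-4-one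
Conditions: P2O5 in CH3SO3H (Eaton's reagent), rt to 40 °C
Reagents that add atoms: none
Why: Intramolecular Friedel–Crafts acylation of a 3-aryloxyacrylic acid (Ruhemann-type chromone closure). P2O5/CH3SO3H converts the acid into a mixed anhydride and then an acylium ion, which the Z alkene holds next to the aryloxy ring. Attack of ring A at the carbon para to the isopropoxy group and ortho to the ether oxygen forms C4–C4a and loss of the C4a proton restores the arene; ring C is thus closed as a six-membered ring by 6-exo attack of the arene on the acyl carbon, with the C4a–C8a bond of the arene inside the new ring. No stereocentre is formed. The selectivity needed is C4a against C8: C4a is activated by a para alkoxy group and is unhindered, whereas C8 lies between O1 and the isopropoxy group and is only ortho-activated. Ring B cannot compete, since closure onto it would give a four-membered ring. Any E isomer present reaches the reactive geometry because the push–pull alkene loses its double-bond character on protonation in the strong acid. The isopropyl ether should survive at this temperature, and its partial loss would only give 12, the product of the next step.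

Step 8
Reactants: 11 3-(3,4-dimethoxyphenyl)-7-isopropoxy-6-methoxychromen-4-one
Product: 12 3-(3,4-dimethoxyphenyl)-7-hydroxy-6-methoxychromen-4-one
Conditions: BCl3, CH2Cl2, −78 to 0 °C; then MeOH/H2O
Reagents that add atoms: none
Why: Lewis-acid dealkylation of an aryl ether; BCl3 cleaves the secondary isopropyl ether much faster than methyl ethers, and with no methoxy group peri to the C4 carbonyl none of the three methyl ethers is activated by chelation.

Step 9
Reactants: 12 3-(3,4-dimethoxyphenyl)-7-hydroxy-6-methoxychromen-4-one; 13 2-methylbut-3-yn-2-ol
Product: 15 3-(3,4-dimethoxyphenyl)-6-methoxy-7-(2-methylbut-3-yn-2-yloxy)chromen-4-one, via propargyl trifluoroacetate 14 (not isolated)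
Conditions: 13, (CF3CO)2O, DBU, MeCN, −5 °C; then 12, CuCl2·2H2O (cat.), DBU, 0 °C
Reagents that add atoms: none
Why: Copper-catalysed propargylic etherification of a phenol with a tertiary propargylic ester; the copper acetylide ionises the trifluoroacetate and the phenoxide is captured at the tertiary carbon, a method suited to acidic, weakly nucleophilic phenols such as a 7-hydroxychromone.

Step 10
Reactants: 15 3-(3,4-dimethoxyphenyl)-6-methoxy-7-(2-methylbut-3-yn-2-yloxy)chromen-4-one
Product: 16 3-(3,4-dimethoxyphenyl)-6-methoxy-7-(2-methylbut-3-en-2-yloxy)chromen-4-one
Conditions: H2 (1 atm), Pd/CaCO3 poisoned with Pb(OAc)2 (Lindlar catalyst), quinoline, EtOAc, rt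
Reagents that add atoms: none
Why: Lindlar semihydrogenation of a terminal alkyne; the poisoned catalyst stops at the alkene and leaves the trisubstituted C2–C3 double bond of the chromone and the tertiary allylic ether intact.

Step 11
Reactants: 16 3-(3,4-dimethoxyphenyl)-6-methoxy-7-(2-methylbut-3-en-2-yloxy)chromen-4-one
Product: 18 3-(3,4-dimethoxyphenyl)-7-hydroxy-6-methoxy-8-(3-methylbut-2-enyl)chromen-4-one, via ortho-dienone 17 (not isolated)
Conditions: PhNEt2, 180 °C, argon
Reagents that add atoms: none
Why: Aromatic Claisen rearrangement ([3,3] sigmatropic shift); the allyl unit is transferred with allylic inversion, so the tertiary ether gives the linear prenyl group at C8, the only ortho position that can rearomatise because C6 carries OMe, and tautomerisation of the dienone gives the phenol.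

## Compound list

1 | isovanillin (3-hydroxy-4-methoxybenzaldehyde) | COc1ccc(C=O)cc1O | starting material
2 | 3-isopropoxy-4-methoxybenzaldehyde | COc1ccc(C=O)cc1OC(C)C | intermediate
3 | 3-isopropoxy-4-methoxyphenyl formate | COc1ccc(OC=O)cc1OC(C)C | intermediate (not isolated)
4 | 3-isopropoxy-4-methoxyphenol | COc1ccc(O)cc1OC(C)C | intermediate
5 | methyl (3,4-dimethoxyphenyl)acetate | COC(=O)Cc1ccc(OC)c(OC)c1 | starting material
6 | methyl formate | COC=O | starting material
7 | methyl (Z)-2-(3,4-dimethoxyphenyl)-3-hydroxyacrylate | COc1ccc(/C(C(=O)OC)=C/O)cc1OC | intermediate
8 | methyl (Z)-2-(3,4-dimethoxyphenyl)-3-(4-methylphenylsulfonyloxy)acrylate | COc1ccc(/C(C(=O)OC)=C/OS(=O)(=O)c2ccc(C)cc2)cc1OC | intermediate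
9 | methyl (Z)-2-(3,4-dimethoxyphenyl)-3-(3-isopropoxy-4-methoxyphenoxy)acrylate | COc1ccc(/C(C(=O)OC)=C/Oc2ccc(OC)c(OC(C)C)c2)cc1OC | intermediate
10 | (Z)-2-(3,4-dimethoxyphenyl)-3-(3-isopropoxy-4-methoxyphenoxy)acrylic acid | COc1ccc(/C(C(=O)O)=C/Oc2ccc(OC)c(OC(C)C)c2)cc1OC | intermediate
11 | 3-(3,4-dimethoxyphenyl)-7-isopropoxy-6-methoxychromen-4-one | COc1ccc(-c2coc3cc(OC(C)C)c(OC)cc3c2=O)cc1OC | intermediate
12 | 3-(3,4-dimethoxyphenyl)-7-hydroxy-6-methoxychromen-4-one | COc1ccc(-c2coc3cc(O)c(OC)cc3c2=O)cc1OC | intermediate
13 | 2-methylbut-3-yn-2-ol | CC(C)(O)C#C | starting material
14 | 2-methylbut-3-yn-2-yl trifluoroacetate | CC(C)(OC(=O)C(F)(F)F)C#C | intermediate (not isolated)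
15 | 3-(3,4-dimethoxyphenyl)-6-methoxy-7-(2-methylbut-3-yn-2-yloxy)chromen-4-one | COc1ccc(-c2coc3cc(OC(C)(C)C#C)c(OC)cc3c2=O)cc1OC | intermediate
16 | 3-(3,4-dimethoxyphenyl)-6-methoxy-7-(2-methylbut-3-en-2-yloxy)chromen-4-one | COc1ccc(-c2coc3cc(OC(C)(C)C=C)c(OC)cc3c2=O)cc1OC | intermediate
17 | 3-(3,4-dimethoxyphenyl)-6-methoxy-8-(3-methylbut-2-enyl)-8H-chromene-4,7-dione (racemic at C8, transient) | COC1=CC2=C(OC=C(c3ccc(OC)c(OC)c3)C2=O)C(CC=C(C)C)C1=O | intermediate (not isolated)
18 | 3-(3,4-dimethoxyphenyl)-7-hydroxy-6-methoxy-8-(3-methylbut-2-enyl)chromen-4-one | COc1ccc(-c2coc3c(CC=C(C)C)c(O)c(OC)cc3c2=O)cc1OC | target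

## Step count and risks

Total: 11 steps. Longest linear sequence: 9 steps (steps 1, 2 and 5–11 from isovanillin 1; the arm from ester 5 through steps 3, 4 and 5–11 is equally long).

**Step 7 (key step).** The most likely failure is slow closure. The acyl cation is stabilised by the β-oxygen of the push–pull system and is a weak electrophile, so protolytic cleavage of the enol ether or intermolecular acylation of ring B could overtake ring formation. Incomplete equilibration of any E acid would lower conversion further. The fallback changes the order of bond formation. It sets out from phenol 4, which is C-acylated at the position para to the isopropoxy group with (3,4-dimethoxyphenyl)acetic acid in BF3·OEt2. This gives the deoxybenzoin 2-(3,4-dimethoxyphenyl)-1-(2-hydroxy-4-isopropoxy-5-methoxyphenyl)ethanone F1. Heating F1 with N,N-dimethylformamide dimethyl acetal supplies C2 and closes ring C, and the route is rejoined at 11.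

**Step 5.** The phenoxide may attack sulfur of the enol tosylate (sulfonyl transfer to the phenol) instead of the β-carbon. The α-aryl group also lowers the electrophilicity of the acrylate, so addition may be sluggish. Loss of alkene geometry is tolerable. The fallback sets out from enol 7, which is converted with oxalyl chloride and DMF into the vinyl chloride methyl (Z)-3-chloro-2-(3,4-dimethoxyphenyl)acrylate F2 (either geometry serves). F2 has no sulfonyl centre to divert the nucleophile and is displaced by phenol 4 with K2CO3 in DMF, returning to the route at 9.

**Step 6.** Hydroxide may add to the β-carbon of the acrylate and expel the aryloxide, reversing step 5. Acyl substitution at the hindered, electronically deactivated ester is likely to be slow, which favours this pathway. The fallback sets out from 9 and cleaves the ester at the alkyl–oxygen bond: LiI in refluxing ethyl acetate demethylates by SN2 attack on the methyl group. The β-carbon is not attacked irreversibly, and acidification gives 10.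

**Step 9.** The tertiary propargylic ester may eliminate to the enyne faster than it is captured, because the phenoxide of 12 is a vinylogous carboxylate of low nucleophilicity and is flanked by the C6 methoxy group. The fallback sets out from 12 and uses a Tsuji–Trost O-allylation. tert-Butyl 2-methylbut-3-en-2-yl carbonate and Pd(PPh3)4 (zerovalent palladium) in THF at 0 °C should give the branched tertiary allyl ether as the kinetic product. The route is rejoined at 16, and step 10 is no longer needed.

**Step 11.** At the temperature of the rearrangement the tertiary allyl ether may fragment (loss of isoprene, regenerating 12). The ortho-prenylphenol product may also cyclise onto O7 to a dimethylchroman. The fallback sets out from 12 and uses cross-coupling. Iodination with N-iodosuccinimide at C8, the only free position ortho to the phenol, gives 3-(3,4-dimethoxyphenyl)-7-hydroxy-8-iodo-6-methoxychromen-4-one F3. Stille coupling of F3 with tributyl(3-methylbut-2-enyl)stannane and Pd(PPh3)4 in DMF attaches the linear prenyl group and returns to the route at 18.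

## Further compounds

F1 | step 7 | 2-(3,4-dimethoxyphenyl)-1-(2-hydroxy-4-isopropoxy-5-methoxyphenyl)ethanone | COc1ccc(CC(=O)c2cc(OC)c(OC(C)C)cc2O)cc1OC
F2 | step 5 | methyl (Z)-3-chloro-2-(3,4-dimethoxyphenyl)acrylate | COc1ccc(/C(C(=O)OC)=C/Cl)cc1OC
F0 | step 6 | none | none
F0 | step 9 | none | none
F3 | step 11 | 3-(3,4-dimethoxyphenyl)-7-hydroxy-8-iodo-6-methoxychromen-4-one | COc1ccc(-c2coc3c(I)c(O)c(OC)cc3c2=O)cc1OC
A1 | alternative 1 | methyl 2-acetoxy-4-hydroxy-5-methoxy-3-(3-methylbut-2-enyl)benzoate | COC(=O)c1cc(OC)c(O)c(CC=C(C)C)c1OC(C)=O
A2 | alternative 1 | methyl 4-acetoxy-3-(3-methylbut-2-enyl)-2-oxo-2H-pyran-5-carboxylate | COC(=O)C1=COC(=O)C(CC=C(C)C)=C1OC(C)=O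
A3 | alternative 1 | 2-methoxy-1,1-bis(trimethylsilyloxy)ethene | COC=C(O[Si](C)(C)C)O[Si](C)(C)C
A4 | alternative 2 | 4-methoxy-2-(3-methylbut-2-enyl)-3-(propan-2-yloxy)phenol | COc1ccc(O)c(CC=C(C)C)c1OC(C)C
A5 | alternative 2 | 4-ethenyl-4-methoxy-2-(3-methylbut-2-enyl)-3-(propan-2-yloxy)cyclobut-2-en-1-one (racemic) | O=C1C(CC=C(C)C)=C(OC(C)C)C1(OC)C=C
A6 | alternative 3 | 3-(3,4-dimethoxyphenyl)-6-methoxy-7-(methoxymethoxy)-8-(3-methylbut-2-enyl)chromen-4-one | COc1ccc(-c2coc3c(CC=C(C)C)c(OCOC)c(OC)cc3c2=O)cc1OC
A7 | alternative 3 | (Z)-1-[2-bromo-5-methoxy-4-(methoxymethoxy)-3-(3-methylbut-2-enyl)phenyl]-2-(3,4-dimethoxyphenyl)-3-hydroxyprop-2-en-1-one | COCOc1c(OC)cc(C(=O)/C(=C\O)c2ccc(OC)c(OC)c2)c(Br)c1CC=C(C)C
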